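Readings and results stem from a simulated flask for substances that don't exist; the scatter is artificial.

I start with an easy step: the flask is charged with 0.10 M of substrate, half the charge of the epsilon run, with the same feed and the same held gas.

- epsilon: substrate 0.20 M (fed, over 20 min); gas 31 mM (held); run made earlier; the fed solution adds 0.25 times the starting volume
- flask: substrate 0.10 M (fed, over 20 min); gas 31 mM (held); time 10 h; the fed solution adds 0.25 times the starting volume

epsilon run (percent of the substrate charged)

| time / min | substrate / % | product / % |
|---|---|---|
| 5.00 | 23.2 | 2.0 |
| 15.0 | 58.2 | 17.0 |
| 30.0 | 50.5 | 50.5 |
| 40.0 | 35.4 | 64.7 |
| 60.0 | 17.5 | 82.3 |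

(readings scatter by 0.5 percentage points)

- amounts are per litre of the starting volume; all of the dose is in the solution fed
- the numbers in the tables scatter with a standard deviation of 0.5 percentage points
- at the start none of the gas is in solution
- a reading or a percentage of product counts all its forms, free or not
- the reaction counts as stopped when no species that holds the substrate changes by six tenths of a point or more over the second half of the time
- percentages count the whole charge, also what has not yet gone in

- why nothing more happens at 10 h, or that something still does (forward and back rates have come level / it is still moving / all of the substrate has reacted)
- conversion of substrate at 10 h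
- amount of product at 10 h, in percent of the substrate charged

In epsilon the two readings at 60.0 min add to 99.8%, so I see no third holder of the substrate. Next I ask how fast it goes. After the feed, substrate falls from 50.5% at 30.0 min to 17.5% at 60.0 min, which gives k = 0.0353 min⁻¹. I define k as the fraction of the substrate present that reacts per minute with the gas held, a pseudo-first-order constant.

A second way uses other readings. During the feed, product rises by 15 percentage points between 5.00 min and 15.0 min while substrate averages 40.7%, which gives 0.0369 min⁻¹. The two agree, so I trust k as a reading. But neither way uses a substrate reading below 17.5%, so neither shows what level substrate falls towards.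

From k the half-life is 19.6 min, so 10 h is 30.6 half-lives. Because that time is far longer, I take whatever stands in the flask at 10 h to be an end state, not a slow tail. I also reckon that the feed ends with 71.7% of the charge as substrate.

The forecast gives 100% conversion, 100% product and the verdict "all of the substrate has reacted", though it grants that “a floor of a few percent cannot be excluded”.

The flask gives 97.5% conversion and 97.5% product, and at 10 h forward and back rates have come level. Its substrate stands at 71.8% at the end of the feed, as k said, and at 2.47% from 5.00 h to 100 h.

    substrate + reagent ⇌ product (K = 36.0 M⁻¹, k = 1.20 M⁻¹ min⁻¹)
    gas ⇌ reagent, rate k2*(csat - [reagent]) (kL = 9.40 min⁻¹)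
    crystals ⇌ product, rate k3*(cs3 - [product]) while solid is left; crystals form when [product] > cs3 (solubility = 2.20 mM, k = 7.80 min⁻¹)

From 71.7%, k reaches that level in 95.4 min. A neighbour flask charged with 0.025 M ends with 9.9% as substrate, a level k reaches in 56.1 min, also well inside the time. Per starting volume, the flask keeps 2.46 mM of substrate and the neighbour 2.48 mM.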